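**Plan**
- **Numbering of each half.** C1 is the ketone carbon, C2=C3 the ring alkene, C4 the carbinol, and C5/C6 the epoxide (C6 next to C1). Ca is the O–CH on C3, Cd the CH on C2, and Ce the CH(CH3)–O carbon.
- **Cuts.** Ca–Ca′ and Cd–Cd′ of the central cycloocta-1,5-diene (retro-[4+4]) and both O–Ce bonds (retro-oxa-6π) give two identical dienals. Further cuts are Cd=Ce (olefination), C1=O/C4–OH back to a 1,4-peroxide, retro-[4+2] loss of O2, and the C5–C6 bond (retro-6π). These lead to a flat, achiral 4,5-disubstituted oxepine.
- **Enabling feature.** Ring C1–C6 carries an epoxide on C5/C6, the C2=C3 alkene, and 1,4-oxygens on C1/C4 that both lie anti to the epoxide. It is therefore an O2 adduct of a benzene oxide, and its six carbons plus the epoxide oxygen are the seven ring atoms of an oxepine.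
- **Forward order.** Furan + alkyne → oxanorbornadiene → oxaquadricyclane → oxepine (7-ring) → carbocycle + oxirane + peroxide bridge → hydroxy enone. The C4–OH then tells the two identical CH2O arms apart, olefination follows, and both pyrans and the eight-membered ring form in one cascade.
- **Stereochemistry.** The cis-epoxide comes from disrotation and C4 from anti attack of singlet oxygen. The absolute sense comes from a cinchona base that desymmetrises the meso endoperoxide. Ca, Cd and Ce (twice each) come from dimerisation anti to epoxide and methyl, steered by a removable di-tert-butylsilanol on C4–O.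

Key step: step 5

Assumption: the sense of induction of the cinchona catalyst on the new meso endoperoxide 9 cannot be derived with certainty, so the pseudo-enantiomer (quinine or quinidine series) that gives 10 is chosen by trial.

Step 1
Reactants: 1 furan; 2 dimethyl acetylenedicarboxylate
Product: 3 dimethyl 7-oxabicyclo[2.2.1]hepta-2,5-diene-2,3-dicarboxylate (meso)
Conditions: furan (excess), neat, rt, dark
Reagents that add atoms: none
Why: The Diels–Alder reaction of electron-rich furan with the doubly activated alkyne should stop at the 1:1 adduct when furan is in excess; the two bridgehead centres are fixed cis by the bicycle (meso) and are erased in step 2.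

Step 2
Reactants: 3 oxanorbornadiene diester
Product: 5 dimethyl oxepine-4,5-dicarboxylate, via oxaquadricyclane diester 4 (not isolated)
Conditions: hν (medium-pressure Hg, Pyrex), Et2O, −10 °C; evaporate; toluene, 110 °C
Reagents that add atoms: none
Why: Intramolecular [2+2] photocycloaddition of the two facing C=C bonds (norbornadiene-to-quadricyclane type), followed by thermal cycloreversion of the strained cage through a carbonyl ylide, is the established entry to oxepine-4,5-dicarboxylates and puts the two ester carbons (future Ca and Cd) on adjacent ring carbons; no stereocentre remains.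

Step 3
Reactants: 5 dimethyl oxepine-4,5-dicarboxylate
Product: 6 oxepine-4,5-diyldimethanol
Conditions: DIBAL-H (4.5 equiv), CH2Cl2/THF, −78 → −20 °C; aq Rochelle salt; Et3N-deactivated SiO2
Reagents that add atoms: none
Why: DIBAL-H 1,2-reduction of conjugated esters to allylic alcohols should leave the trienol-ether ring untouched, and the non-acidic tartrate work-up guards the acid-labile oxepine/arene oxide pair against aromatisation.

Step 4
Reactants: 6 oxepine-4,5-diyldimethanol
Product: 7 4,5-bis[(4-methoxybenzyloxy)methyl]oxepine
Conditions: NaH, PMBCl, Bu4NI (cat.), THF/DMF, 0 °C → rt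
Reagents that add atoms: 4-methoxybenzyl chloride, COc1ccc(CCl)cc1
Why: Williamson etherification under purely basic conditions, which oxepines tolerate, installs two identical arms so that the later endoperoxide is meso and each arm can be addressed oxidatively.

Step 5
Reactants: 7 4,5-bis[(4-methoxybenzyloxy)methyl]oxepine
Product: 10 (1R,5S,6R)-5-hydroxy-3,4-bis[(4-methoxybenzyloxy)methyl]-7-oxabicyclo[4.1.0]hept-3-en-2-one, via arene oxide tautomer 8 (not isolated), via anti-endoperoxide 9 (not isolated)
Conditions: O2, tetraphenylporphyrin (1 mol %), hν (λ > 550 nm), CH2Cl2, −60 °C; Ar purge; 9-O-acetylcupreine or 9-O-acetylcupreidine (10 mol %, the pseudo-enantiomer that gives 10), −30 °C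
Reagents that add atoms: dioxygen, O=O
Why: Oxepine 7 equilibrates rapidly with its valence tautomer 8 by a thermally allowed disrotatory 6π electrocyclisation that joins the two O-bound carbons (future C5–C6), so the seven-membered heterocycle contracts to the six-membered carbocycle with the ring oxygen left as the oxirane; singlet oxygen then adds to the s-cis diene C1=C2–C3=C4 of 8 in a suprafacial [4+2] cycloaddition to give 9, and the chiral tertiary amine removes one of the two enantiotopic bridgehead hydrogens with concerted O–O cleavage (Kornblum–DeLaMare rearrangement) to leave C1=O and C4–OH. The closest known reaction types are the singlet-oxygen trapping of benzene oxide/oxepine pairs as anti endoperoxides and the cinchona-base-catalysed desymmetrising Kornblum–DeLaMare rearrangement of meso bicyclic endoperoxides. Ring closures: carbocycle and oxirane form together by transannular 6π closure, and the 1,2-dioxane bridge forms by concerted [4+2] addition and is opened again in the same flask. Stereocontrol: the cis-epoxide (C5, C6) is the only outcome of disrotation within the ring, the C1–O and C4–O bonds form on the face opposite the oxirane oxygen so that C4–OH ends anti to the epoxide, and the absolute configuration comes from the catalyst's choice between the enantiotopic C1–H and C4–H, which is possible only because the two identical CH2OPMB arms make 9 meso. The step needs capture of 8 rather than the enol-ether bonds of 7, [4+2] rather than ene reaction at the CH2O groups, and no direct excitation of 7; the locked planar s-cis diene of 8 (Curtin–Hammett drain of the equilibrium) and light absorbed only by the sensitiser should secure this. Working at or below −30 °C with a weak amine base should keep 9 from rearranging to its bis-epoxide isomer and 10 from drifting to the 1,4-dione or aromatising.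

Step 6
Reactants: 10 hydroxy enone bis-PMB ether
Product: 11 p-methoxybenzylidene acetal spanning C4–O and C3–CH2O (aryl equatorial) that carries a free C2–CH2OH
Conditions: DDQ (2.3 equiv), 4 Å MS, CH2Cl2, 0 °C; then pH 7 buffer
Reagents that add atoms: none
Why: In this DDQ oxidation of PMB ethers, hydride abstraction gives an oxocarbenium ion on each arm; the one on C3–CH2O is trapped by the neighbouring C4–OH as a six-membered benzylidene acetal (oxidative acetalisation, aryl equatorial under chair control), whereas the one on C2–CH2O has no hydroxyl in reach (eight-membered ring) and is hydrolysed on work-up, so the two identical arms are told apart.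

Step 7
Reactants: 11 acetal alcohol
Product: 12 C2-carbaldehyde (acetal retained)
Conditions: DMP, pyridine, CH2Cl2, 0 °C → rt
Reagents that add atoms: none
Why: Dess–Martin oxidation of the only free (primary allylic) alcohol under buffered, non-aqueous conditions should spare acetal, epoxide and enone.

Step 8
Reactants: 12 C2-carbaldehyde; 13 5-(ethylsulfonyl)-1-phenyl-1H-tetrazole
Product: 14 C2-[(E)-prop-1-enyl] acetal
Conditions: 13, KHMDS, DME, −78 °C; then 12, −78 → −20 °C; aq NH4Cl
Reagents that add atoms: none
Why: In this Julia–Kocienski olefination the potassium anion of the phenyltetrazolyl sulfone adds to the aldehyde faster than to the hindered ketone, and anti-selective addition, Smiles rearrangement and anti elimination should favour the E-alkene, while any Z-isomer would converge in step 12 because the reversible oxa-6π closure erases the alkene geometry.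

Step 9
Reactants: 14 propenyl acetal
Product: 15 (1R,5S,6R)-5-hydroxy-4-(hydroxymethyl)-3-[(E)-prop-1-enyl]-7-oxabicyclo[4.1.0]hept-3-en-2-one
Conditions: AcOH/H2O/THF (3:1:1), rt
Reagents that add atoms: none
Why: Mild acid hydrolysis of the electron-rich p-methoxybenzylidene acetal should free both hydroxyls without opening the keto-epoxide; no stereocentre is touched.

Step 10
Reactants: 15 monomer diol
Product: 16 primary triethylsilyl ether of 15 (C4–OH free)
Conditions: TESCl (1.05 equiv), imidazole, CH2Cl2, −40 °C
Reagents that add atoms: chlorotriethylsilane, CC[Si](Cl)(CC)CC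
Why: In this sterically controlled silylation, one equivalent of TESCl at low temperature should take the primary allylic hydroxyl and leave the flanked secondary C4–OH free.

Step 11
Reactants: 16 primary TES ether
Product: 19 C4-O-[di-tert-butyl(hydroxy)silyl] monomer that has a free C3–CH2OH, via silyl triflate 17 (not isolated), via TES-protected alkoxysilanol 18 (not isolated)
Conditions: tBu2Si(OTf)2, 2,6-lutidine, CH2Cl2, −20 → 0 °C; sat. aq NaHCO3; then AcOH/H2O/THF, 0 °C → rt
Reagents that add atoms: di-tert-butylsilyl bis(trifluoromethanesulfonate), CC(C)(C)[Si](OS(=O)(=O)C(F)(F)F)(OS(=O)(=O)C(F)(F)F)C(C)(C)C; water, O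
Why: Silylation of the lone secondary alcohol with the bis-triflate stops at the alkoxysilyl triflate because no second hydroxyl is in reach, aqueous bicarbonate hydrolyses Si–OTf to the hindered, non-condensing silanol (the standard preparation of di-tert-butylsilanol ethers), and dilute acetic acid then removes only the primary TES ether.

Step 12
Reactants: 19 alkoxysilanol monomer (two molecules)
Product: 22 bis[di-tert-butyl(hydroxy)silyl] ether of epoxytwinol A (C2-symmetric [4+4] dimer), via dienal 20 (not isolated), via 2H-pyran 21 (not isolated)
Conditions: MnO2, CH2Cl2, rt; filter; concentrate; toluene (concentrated), rt, dark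
Reagents that add atoms: none
Why: MnO2 oxidises only the primary allylic alcohol, dienal 20 closes reversibly by disrotatory oxa-6π electrocyclisation to both Ce-epimeric 2H-pyrans, and of these 21 (methyl syn to the epoxide) should dimerise head-to-head in a formal [4+4] cycloaddition on the diene face anti to both methyl and epoxide, forming Ca–Ca′ and Cd–Cd′ suprafacially so that all six new stereocentres follow from the ring stereocentres under Curtin–Hammett control, while the bulky silanol groups on the reacting face hinder the competing [4+2] mode and pair the two halves by Si–OH hydrogen bonds (alkoxysilanol-assisted oxidation/oxa-6π/[4+4] dimerisation cascade of 2H-pyrans).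

Step 13
Reactants: 22 bis-silanol dimer
Product: 23 epoxytwinol A
Conditions: Et3N·3HF, MeCN, rt
Reagents that add atoms: none
Why: Fluoride-mediated Si–O cleavage under buffered conditions at room temperature should remove both silanol helpers without epoxide opening or thermal isomerisation of the [4+4] adduct; no stereocentre is touched.

**Compound list**
1 | furan | c1ccoc1 | starting material
2 | dimethyl acetylenedicarboxylate | COC(=O)C#CC(=O)OC | starting material
3 | dimethyl 7-oxabicyclo[2.2.1]hepta-2,5-diene-2,3-dicarboxylate (meso) | O1[C@H]2C=C[C@@H]1C(C(=O)OC)=C2C(=O)OC | intermediate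
4 | dimethyl 3-oxatetracyclo[3.2.0.0(2,7).0(4,6)]heptane-1,5-dicarboxylate (oxaquadricyclane, meso) | O1[C@H]2[C@H]3[C@H]4[C@@H]1[C@@]4(C(=O)OC)[C@@]23C(=O)OC | intermediate
5 | dimethyl oxepine-4,5-dicarboxylate | COC(=O)C1=C(C(=O)OC)C=COC=C1 | intermediate
6 | oxepine-4,5-diyldimethanol | OCC1=C(CO)C=COC=C1 | intermediate
7 | 4,5-bis[(4-methoxybenzyloxy)methyl]oxepine | COc1ccc(COCC2=C(COCc3ccc(OC)cc3)C=COC=C2)cc1 | intermediate
8 | 3,4-bis[(4-methoxybenzyloxy)methyl]-7-oxabicyclo[4.1.0]hepta-2,4-diene (cis-fused meso arene oxide) | COc1ccc(COCC2=C[C@H]3O[C@H]3C=C2COCc2ccc(OC)cc2)cc1 | intermediate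
9 | 8,9-bis[(4-methoxybenzyloxy)methyl]-3,6,7-trioxatricyclo[3.2.2.0(2,4)]non-8-ene, peroxide bridge anti to the oxirane oxygen (meso) | COc1ccc(COCC2=C(COCc3ccc(OC)cc3)[C@H]4OO[C@@H]2[C@H]5O[C@@H]45)cc1 | intermediate
10 | (1R,5S,6R)-5-hydroxy-3,4-bis[(4-methoxybenzyloxy)methyl]-7-oxabicyclo[4.1.0]hept-3-en-2-one (OH anti to epoxide) | COc1ccc(COCC2=C(COCc3ccc(OC)cc3)C(=O)[C@@H]3O[C@@H]3[C@H]2O)cc1 | intermediate
11 | p-methoxybenzylidene acetal of C4–OH/C3–CH2OH (aryl equatorial), free C2–CH2OH, ring configuration as in 10 | OCC1=C2CO[C@H](c3ccc(OC)cc3)O[C@@H]2[C@H]3O[C@H]3C1=O | intermediate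
12 | corresponding C2-carbaldehyde | O=CC1=C2CO[C@H](c3ccc(OC)cc3)O[C@@H]2[C@H]3O[C@H]3C1=O | intermediate
13 | 5-(ethylsulfonyl)-1-phenyl-1H-tetrazole | CCS(=O)(=O)c1nnnn1-c1ccccc1 | starting material
14 | C2-[(E)-prop-1-enyl] p-methoxybenzylidene acetal | C/C=C/C1=C2CO[C@H](c3ccc(OC)cc3)O[C@@H]2[C@H]3O[C@H]3C1=O | intermediate
15 | (1R,5S,6R)-5-hydroxy-4-(hydroxymethyl)-3-[(E)-prop-1-enyl]-7-oxabicyclo[4.1.0]hept-3-en-2-one | C/C=C/C1=C(CO)[C@H](O)[C@H]2O[C@H]2C1=O | intermediate
16 | primary triethylsilyl ether of 15 | C/C=C/C1=C(CO[Si](CC)(CC)CC)[C@H](O)[C@H]2O[C@H]2C1=O | intermediate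
17 | C4-O-di-tert-butyl(triflyloxy)silyl ether of 16 | C/C=C/C1=C(CO[Si](CC)(CC)CC)[C@H](O[Si](OS(=O)(=O)C(F)(F)F)(C(C)(C)C)C(C)(C)C)[C@H]2O[C@H]2C1=O | intermediate
18 | C4-O-di-tert-butyl(hydroxy)silyl ether of 16 | C/C=C/C1=C(CO[Si](CC)(CC)CC)[C@H](O[Si](O)(C(C)(C)C)C(C)(C)C)[C@H]2O[C@H]2C1=O | intermediate
19 | C4-O-di-tert-butyl(hydroxy)silyl ether of 15 (primary OH free) | C/C=C/C1=C(CO)[C@H](O[Si](O)(C(C)(C)C)C(C)(C)C)[C@H]2O[C@H]2C1=O | intermediate
20 | corresponding C3-carbaldehyde (dienal) | C/C=C/C1=C(C=O)[C@H](O[Si](O)(C(C)(C)C)C(C)(C)C)[C@H]2O[C@H]2C1=O | intermediate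
21 | (2R)-2-methyl-2H-pyran valence isomer of 20, methyl syn to the epoxide | C[C@H]1OC=C2C(=C1)C(=O)[C@@H]1O[C@@H]1[C@H]2O[Si](O)(C(C)(C)C)C(C)(C)C | intermediate
22 | bis[di-tert-butyl(hydroxy)silyl] ether of epoxytwinol A | C[C@H]1O[C@H]2C3=C(C(=O)[C@@H]4O[C@@H]4[C@H]3O[Si](O)(C(C)(C)C)C(C)(C)C)[C@@H]1[C@H]1C3=C([C@H](O[Si](O)(C(C)(C)C)C(C)(C)C)[C@H]4O[C@H]4C3=O)[C@@H]2O[C@@H]1C | intermediate
23 | epoxytwinol A | C[C@H]1O[C@H]2C3=C(C(=O)[C@@H]4O[C@@H]4[C@H]3O)[C@@H]1[C@H]1C3=C([C@H](O)[C@H]4O[C@H]4C3=O)[C@@H]2O[C@@H]1C | target

Total step count: 13. Longest linear sequence: 13 steps (1/2 → 23).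

**Steps most likely to fail**

**Step 12.** The 2H-pyrans may prefer the [4+2] mode, may pair as unlike Ce-epimers, or the silanols may condense instead of templating. The fallback drops the silicon helper and sets out from 15. MnO2 in CH2Cl2 oxidises the primary alcohol selectively to the unprotected dienal F5. This equilibrates with the unprotected 2H-pyran F6. The mixture is concentrated and left neat at room temperature, and the [4+4] adduct is separated by chromatography from the [4+2] dimers formed alongside. This path comes back to the route directly at 23 and bypasses steps 10, 11 and 13.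

**Step 5.** The base may discriminate poorly between the enantiotopic bridgehead hydrogens, the endoperoxide may rearrange thermally, or the product may isomerise further under base.
- The fallback sets out from 7. The photooxygenation is run as written, but the cold solution of 9 is reduced in situ with thiourea (MeOH, −30 → 0 °C) to the meso 2,3-bis[(4-methoxybenzyloxy)methyl]-5,6-epoxycyclohex-2-ene-1,4-diol F1.
- Lipase-catalysed acetylation with vinyl acetate in MTBE desymmetrises F1 to the C4-monoacetate F2. Hydrolysis of the meso diacetate with the same enzyme reaches the other enantiotopic position if needed.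
- Oxidation of the remaining allylic alcohol (MnO2 or DMP) gives the 4-acetoxy enone F3.
- Lipase-catalysed methanolysis frees C4–OH, and the path comes back at 10.

**Step 8.** The carbanion may deprotonate the vinylogously acidic C4–H or C3–CH2 positions of the aldehyde, which leads to epoxide opening and aromatisation, or alkene geometry control may be poor. The fallback replaces olefination by addition and elimination and sets out from 12. Non-basic 1,2-addition of diethylzinc (Ti(OiPr)4, toluene, −20 °C) to the aldehyde gives the C2-(1-hydroxypropyl) acetal F4 as an epimer mixture whose new centre is destroyed next. Dehydration with Martin sulfurane (or Burgess reagent) towards the only available β-hydrogens gives the conjugated E-propenyl compound, and the path comes back at 14.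

**Further compounds**
F1 | step 5 | meso 2,3-bis[(4-methoxybenzyloxy)methyl]-5,6-epoxycyclohex-2-ene-1,4-diol (both OH anti to epoxide) | O[C@H]1C(COCc2ccc(OC)cc2)=C(COCc2ccc(OC)cc2)[C@@H](O)[C@@H]2O[C@H]12
F2 | step 5 | C4-monoacetate of F1 | CC(=O)O[C@H]1C(COCc2ccc(OC)cc2)=C(COCc2ccc(OC)cc2)[C@@H](O)[C@@H]2O[C@H]12
F3 | step 5 | 4-acetoxy enone (acetate of 10) | CC(=O)O[C@H]1C(COCc2ccc(OC)cc2)=C(COCc2ccc(OC)cc2)C(=O)[C@@H]2O[C@H]12
F4 | step 8 | C2-(1-hydroxypropyl) p-methoxybenzylidene acetal (carbinol epimers) | CCC(O)C1=C2CO[C@H](c3ccc(OC)cc3)O[C@@H]2[C@H]3O[C@H]3C1=O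
F5 | step 12 | unprotected dienal (C3-carbaldehyde of 15) | C/C=C/C1=C(C=O)[C@H](O)[C@H]2O[C@H]2C1=O
F6 | step 12 | unprotected (2R)-2-methyl-2H-pyran valence isomer of F5 | C[C@H]1OC=C2C(=C1)C(=O)[C@@H]1O[C@@H]1[C@H]2O
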